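**Retrosynthetic overview**
1. Target 21 ⇒ enone unveiled last from a (3S,5S)-1,3,5-trioxygenated cyclohexane: the ring oxygen cis to the tertiary OH is oxidised to the ketone, the trans one leaves as mesylate (E1cB).
2. (Z,Z)-diene ⇒ semihydrogenation of a 1,4-diyne ⇒ key disconnection at the C-11–C-12 bond: terminal alkyne 11 (C-11 is the sp C–H carbon) plus 1-bromooct-2-yne 12 (C-12 is the propargylic CH2Br), joined with CuI.
3. Enabling feature: the skipped diene C-10=C-11–C-12H2–C-13=C-14 of the side chain. Its doubly allylic CH2 maps onto a propargylic electrophile and its two cis alkenes onto two alkynes, and seven CH2 groups insulate it from the cyclohexane ring and its base-sensitive aldol.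
4. Alkyne 11 ⇒ aldol of undec-10-yn-2-one 9 with C2-symmetric ketone 7 (homotopic carbonyl faces, so no facial selectivity is needed); 7 ⇒ D-(−)-quinic acid 1 by deoxygenation at C-4 and excision of the carboxyl carbon.
5. Rings: the single carbocycle is never built; it is the cyclohexane of quinic acid carried through. Only a temporary dioxaborinane ring is closed and reopened (step 12) to tell the two ring oxygens apart.

Key step: step 9

Assumption: dec-9-ynoic acid 8 and 1-bromooct-2-yne 12 are taken as catalogue compounds; side-chain locants count from the ring-bound CH2 (C-1), so the chain ketone is C-2 and the skipped diene is C-10=C-11–C-12H2–C-13=C-14.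

**Route**

Step 1
Reactants: 1 D-(−)-quinic acid
Product: 2 methyl quinate
Conditions: MeOH, Amberlyst 15 (sulfonic acid resin), reflux
Reagents that add atoms: methanol, CO
Why: Fischer esterification of the α-hydroxy acid in excess methanol, in which none of the four stereocentres takes part.

Step 2
Reactants: 2 methyl quinate
Product: 3 methyl 3,5-bis-O-(tert-butyldimethylsilyl)quinate
Conditions: TBSCl (2.2 equiv), imidazole, DMF, 0 °C to rt
Reagents that add atoms: tert-butyldimethylsilyl chloride, CC(C)(C)[Si](C)(C)Cl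
Why: Silyl ether formation that should stop at the two outer secondary hydroxyls, because the tertiary C-1 hydroxyl and the C-4 hydroxyl, once flanked by two bulky silyloxy groups, are too hindered.

Step 3
Reactants: 3 methyl 3,5-bis-O-(tert-butyldimethylsilyl)quinate
Product: 4 methyl 3,5-bis-O-(tert-butyldimethylsilyl)-4-O-(1H-imidazol-1-ylcarbonothioyl)quinate
Conditions: 1,1'-thiocarbonyldiimidazole, DMAP (cat.), ClCH2CH2Cl, reflux
Reagents that add atoms: 1,1'-thiocarbonyldiimidazole, S=C(n1ccnc1)n1ccnc1
Why: Thioacylation of the only remaining secondary alcohol gives the imidazolide required for a Barton–McCombie deoxygenation, the tertiary hydroxyl being unreactive.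

Step 4
Reactants: 4 methyl 3,5-bis-O-(tert-butyldimethylsilyl)-4-O-(1H-imidazol-1-ylcarbonothioyl)quinate
Product: 5 methyl (3S,5S)-3,5-bis[(tert-butyldimethylsilyl)oxy]-1-hydroxycyclohexane-1-carboxylate
Conditions: Bu3SnH, AIBN (cat.), toluene, 100 °C
Reagents that add atoms: none
Why: Barton–McCombie radical deoxygenation removes the C-4 oxygen without touching C-3 and C-5, after which the two silyloxy-bearing ring arms are identical and C-1 is no longer a stereocentre.

Step 5
Reactants: 5 methyl (3S,5S)-3,5-bis[(tert-butyldimethylsilyl)oxy]-1-hydroxycyclohexane-1-carboxylate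
Product: 6 (3S,5S)-3,5-bis[(tert-butyldimethylsilyl)oxy]-1-(hydroxymethyl)cyclohexan-1-ol
Conditions: LiAlH4, Et2O, 0 °C
Reagents that add atoms: none
Why: Hydride reduction of the ester to the primary alcohol sets up a 1,2-diol, silyl ethers being inert to LiAlH4.

Step 6
Reactants: 6 (3S,5S)-3,5-bis[(tert-butyldimethylsilyl)oxy]-1-(hydroxymethyl)cyclohexan-1-ol
Product: 7 (3S,5S)-3,5-bis[(tert-butyldimethylsilyl)oxy]cyclohexan-1-one
Conditions: NaIO4, THF/H2O, 0 °C to rt
Reagents that add atoms: none
Why: Malaprade glycol cleavage excises the exocyclic carbon as formaldehyde and leaves the C2-symmetric trans-disilyloxy ketone, whose two stereocentres come unchanged from quinic acid.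

Step 7
Reactants: 8 dec-9-ynoic acid
Product: 9 undec-10-yn-2-one
Conditions: MeLi (3.2 equiv), THF, 0 °C to rt; inverse quench into 1 M HCl, 0 °C
Reagents that add atoms: methyllithium, C[Li]
Why: Methyl ketone synthesis by addition of methyllithium to the lithium carboxylate, the doubly charged adduct resisting a second addition until the quench, where the lithiated alkyne terminus is reprotonated as well.

Step 8
Reactants: 9 undec-10-yn-2-one; 7 (3S,5S)-3,5-bis[(tert-butyldimethylsilyl)oxy]cyclohexan-1-one
Product: 11 1-[(3S,5S)-3,5-bis[(tert-butyldimethylsilyl)oxy]-1-hydroxycyclohexyl]undec-10-yn-2-one, via lithium enolate 10 (not isolated)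
Conditions: LiN(SiMe3)2 (1.05 equiv), THF, −78 °C; then 7, −78 °C; AcOH, −78 °C
Reagents that add atoms: none
Why: Directed aldol addition of the kinetic methyl-side lithium enolate to a cyclohexanone; the two carbonyl faces of C2-symmetric 7 are homotopic, so a single adduct must form without any facial selectivity, its tertiary hydroxyl lying cis to one ring silyloxy group and trans to the other while the carbinol carbon itself is not yet stereogenic.

Step 9
Reactants: 11 1-[(3S,5S)-3,5-bis[(tert-butyldimethylsilyl)oxy]-1-hydroxycyclohexyl]undec-10-yn-2-one; 12 1-bromooct-2-yne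
Product: 14 1-[(3S,5S)-3,5-bis[(tert-butyldimethylsilyl)oxy]-1-hydroxycyclohexyl]nonadeca-10,13-diyn-2-one, via copper acetylide 13 (not isolated)
Conditions: CuI (1.0 equiv), K2CO3 (1.5 equiv), DMF, rt
Reagents that add atoms: none
Why: Carbonate deprotonates the terminal alkyne once it is π-bound to monovalent copper, and the resulting copper acetylide 13 displaces bromide at the propargylic CH2 of 12 (formally through a trivalent copper intermediate and reductive elimination), forging the C-11–C-12 bond. The closest known reaction type is the CuI/carbonate coupling of terminal alkynes with propargylic halides used to assemble skipped polyynes. No ring is closed and no stereocentre is created; both cis alkenes of the target are stored in the product as triple bonds, so the complete C25 skeleton and its unsaturation pattern arise in this one union of a C17 and a C8 fragment. The selectivity needed is attack at the α-carbon of the propargylic bromide rather than the γ-carbon (allenyne), secured by the unhindered primary bromide and the soft copper nucleophile, together with chemoselective C-alkynylation beside the free tertiary aldol, the ketone and the silyl ethers, secured by a mild heterogeneous base that metallates only the copper-activated sp C–H.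

Step 10
Reactants: 14 1-[(3S,5S)-3,5-bis[(tert-butyldimethylsilyl)oxy]-1-hydroxycyclohexyl]nonadeca-10,13-diyn-2-one
Product: 15 (10Z,13Z)-1-[(3S,5S)-3,5-bis[(tert-butyldimethylsilyl)oxy]-1-hydroxycyclohexyl]nonadeca-10,13-dien-2-one
Conditions: H2 (1 atm), Pd/CaCO3 poisoned with Pb(OAc)2 (Lindlar catalyst), quinoline, EtOAc, rt, stopped after 2 equiv of H2
Reagents that add atoms: none
Why: Lindlar semihydrogenation delivers H2 syn to each triple bond on the poisoned palladium surface, which fixes both new double bonds as Z, while ketone, silyl ethers and tertiary alcohol are inert.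

Step 11
Reactants: 15 (10Z,13Z)-1-[(3S,5S)-3,5-bis[(tert-butyldimethylsilyl)oxy]-1-hydroxycyclohexyl]nonadeca-10,13-dien-2-one
Product: 16 (10Z,13Z)-1-[(3S,5S)-1,3,5-trihydroxycyclohexyl]nonadeca-10,13-dien-2-one
Conditions: HF·pyridine, pyridine/THF, 0 °C to rt
Reagents that add atoms: none
Why: Fluoride-mediated desilylation under buffered, non-basic conditions should free both secondary hydroxyls without retro-aldol cleavage of the β-hydroxy ketone or isomerisation of the skipped diene.

Step 12
Reactants: 16 (10Z,13Z)-1-[(3S,5S)-1,3,5-trihydroxycyclohexyl]nonadeca-10,13-dien-2-one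
Product: 19 (1S,3S,5S)-3,5-dihydroxy-3-[(10Z,13Z)-2-oxononadeca-10,13-dien-1-yl]cyclohexyl methanesulfonate, via cyclic boronate 17 (not isolated), via boronate mesylate 18 (not isolated)
Conditions: PhB(OH)2 (1.05 equiv), 4 Å molecular sieves, CH2Cl2, rt; then Et3N, MsCl, 0 °C; then pinacol, rt
Reagents that add atoms: methanesulfonyl chloride, CS(=O)(=O)Cl (phenylboronic acid, OB(O)c1ccccc1, leaves atoms only in 17 and 18)
Why: Transient boronate protection followed by sulfonylation: only the tertiary hydroxyl and the secondary hydroxyl cis to it can be bridged by boron (1,3-diaxial dioxaborinane), so the mesyl group must go to the trans hydroxyl, and this differentiation, dictated by the trans relation of the ring oxygens inherited from quinic acid and not by any selectivity, turns the carbinol carbon into a stereocentre of defined S configuration before pinacol strips the boronate.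

Step 13
Reactants: 19 (1S,3S,5S)-3,5-dihydroxy-3-[(10Z,13Z)-2-oxononadeca-10,13-dien-1-yl]cyclohexyl methanesulfonate
Product: 21 (5S)-5-hydroxy-5-[(10Z,13Z)-2-oxononadeca-10,13-dien-1-yl]cyclohex-2-en-1-one (CNP0252404.1), via mesyloxy ketone 20 (not isolated)
Conditions: Dess–Martin periodinane, NaHCO3, CH2Cl2, 0 °C to rt; then Et3N (excess), 0 °C
Reagents that add atoms: none
Why: Dess–Martin oxidation of the only secondary alcohol followed by E1cB elimination of the β-mesylate should give the conjugated enone under conditions too mild to expel the tertiary hydroxyl, so the carbinol stereocentre defined in step 12 is carried into the target unchanged.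

**Compound list**
1 | D-(−)-quinic acid, (1S,3R,4S,5R)-1,3,4,5-tetrahydroxycyclohexane-1-carboxylic acid | O[C@@]1(C(=O)O)C[C@@H](O)[C@@H](O)[C@H](O)C1 | starting material
2 | methyl quinate, methyl (1S,3R,4S,5R)-1,3,4,5-tetrahydroxycyclohexane-1-carboxylate | O[C@@]1(C(=O)OC)C[C@@H](O)[C@@H](O)[C@H](O)C1 | intermediate
3 | methyl 3,5-bis-O-(tert-butyldimethylsilyl)quinate (quinate numbering, ring stereocentres as in 1) | O[C@@]1(C(=O)OC)C[C@@H](O[Si](C)(C)C(C)(C)C)[C@@H](O)[C@H](O[Si](C)(C)C(C)(C)C)C1 | intermediate
4 | methyl 3,5-bis-O-(tert-butyldimethylsilyl)-4-O-(1H-imidazol-1-ylcarbonothioyl)quinate | O[C@@]1(C(=O)OC)C[C@@H](O[Si](C)(C)C(C)(C)C)[C@@H](OC(=S)n2ccnc2)[C@H](O[Si](C)(C)C(C)(C)C)C1 | intermediate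
5 | methyl (3S,5S)-3,5-bis[(tert-butyldimethylsilyl)oxy]-1-hydroxycyclohexane-1-carboxylate (silyloxy groups trans; C-1 not stereogenic) | OC1(C(=O)OC)C[C@@H](O[Si](C)(C)C(C)(C)C)C[C@H](O[Si](C)(C)C(C)(C)C)C1 | intermediate
6 | (3S,5S)-3,5-bis[(tert-butyldimethylsilyl)oxy]-1-(hydroxymethyl)cyclohexan-1-ol | OCC1(O)C[C@@H](O[Si](C)(C)C(C)(C)C)C[C@H](O[Si](C)(C)C(C)(C)C)C1 | intermediate
7 | (3S,5S)-3,5-bis[(tert-butyldimethylsilyl)oxy]cyclohexan-1-one (trans, C2-symmetric) | O=C1C[C@@H](O[Si](C)(C)C(C)(C)C)C[C@H](O[Si](C)(C)C(C)(C)C)C1 | intermediate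
8 | dec-9-ynoic acid | C#CCCCCCCCC(=O)O | starting material
9 | undec-10-yn-2-one | CC(=O)CCCCCCCC#C | intermediate
10 | lithium undec-1-en-10-yn-2-olate (kinetic enolate of 9) | [Li]OC(=C)CCCCCCCC#C | intermediate
11 | 1-[(3S,5S)-3,5-bis[(tert-butyldimethylsilyl)oxy]-1-hydroxycyclohexyl]undec-10-yn-2-one (carbinol carbon not stereogenic) | C#CCCCCCCCC(=O)CC1(O)C[C@@H](O[Si](C)(C)C(C)(C)C)C[C@H](O[Si](C)(C)C(C)(C)C)C1 | intermediate
12 | 1-bromooct-2-yne | CCCCCC#CCBr | starting material
13 | copper acetylide of 11 (Cu on the terminal alkyne carbon) | [Cu]C#CCCCCCCCC(=O)CC1(O)C[C@@H](O[Si](C)(C)C(C)(C)C)C[C@H](O[Si](C)(C)C(C)(C)C)C1 | intermediate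
14 | 1-[(3S,5S)-3,5-bis[(tert-butyldimethylsilyl)oxy]-1-hydroxycyclohexyl]nonadeca-10,13-diyn-2-one | CCCCCC#CCC#CCCCCCCCC(=O)CC1(O)C[C@@H](O[Si](C)(C)C(C)(C)C)C[C@H](O[Si](C)(C)C(C)(C)C)C1 | intermediate
15 | (10Z,13Z)-1-[(3S,5S)-3,5-bis[(tert-butyldimethylsilyl)oxy]-1-hydroxycyclohexyl]nonadeca-10,13-dien-2-one | CCCCC/C=C\C/C=C\CCCCCCCC(=O)CC1(O)C[C@@H](O[Si](C)(C)C(C)(C)C)C[C@H](O[Si](C)(C)C(C)(C)C)C1 | intermediate
16 | (10Z,13Z)-1-[(3S,5S)-1,3,5-trihydroxycyclohexyl]nonadeca-10,13-dien-2-one | CCCCC/C=C\C/C=C\CCCCCCCC(=O)CC1(O)C[C@@H](O)C[C@H](O)C1 | intermediate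
17 | cyclic phenylboronate of 16: B–Ph bridges the tertiary oxygen and the ring oxygen cis to it (2,4-dioxa-3-borabicyclo[3.3.1]nonane), the trans hydroxyl is free | CCCCC/C=C\C/C=C\CCCCCCCC(=O)C[C@]1(OB(c2ccccc2)O3)C[C@@H]3C[C@H](O)C1 | intermediate
18 | methanesulfonate of 17 at the hydroxyl trans to the boronate-bound tertiary oxygen | CCCCC/C=C\C/C=C\CCCCCCCC(=O)C[C@]1(OB(c2ccccc2)O3)C[C@@H]3C[C@H](OS(C)(=O)=O)C1 | intermediate
19 | (1S,3S,5S)-3,5-dihydroxy-3-[(10Z,13Z)-2-oxononadeca-10,13-dien-1-yl]cyclohexyl methanesulfonate (mesylate trans, free secondary OH cis to the tertiary OH) | CCCCC/C=C\C/C=C\CCCCCCCC(=O)C[C@]1(O)C[C@@H](O)C[C@H](OS(C)(=O)=O)C1 | intermediate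
20 | (1R,3S)-3-hydroxy-5-oxo-3-[(10Z,13Z)-2-oxononadeca-10,13-dien-1-yl]cyclohexyl methanesulfonate | CCCCC/C=C\C/C=C\CCCCCCCC(=O)C[C@]1(O)CC(=O)C[C@H](OS(C)(=O)=O)C1 | intermediate
21 | (5S)-5-hydroxy-5-[(10Z,13Z)-2-oxononadeca-10,13-dien-1-yl]cyclohex-2-en-1-one (CNP0252404.1) | CCCCC/C=C\C/C=C\CCCCCCCC(=O)C[C@@]1(O)CC=CC(=O)C1 | target

**Step count and risks**

Total step count: 13. Longest linear sequence: 12 steps (steps 1–6 and 8–13, from quinic acid).

Steps most likely to fail:

1. Step 8 (aldol). The lithium enolate may act as a base towards 7, after which the ring enolate expels silanolate, and any adduct can revert before the quench. Fallback, a Mukaiyama aldol: setting out from 9, enolate 10 is trapped with Me3SiCl to give trimethyl(undec-1-en-10-yn-2-yloxy)silane F1, and this neutral nucleophile is added to 7 under TiCl4 in CH2Cl2 at −78 °C; aqueous work-up should deliver 11, where the route is rejoined.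

2. Step 9 (key coupling). The free tertiary aldol may fragment by retro-aldol under carbonate in DMF, the acetylide may attack the γ-carbon of the propargylic bromide, and the 1,4-diyne may drift prototropically under base. Fallback, reversal of the order of fragment union: setting out from 9 and 12, the same CuI/K2CO3 coupling is run on the robust methyl ketone and should pass through (10-oxoundec-1-yn-1-yl)copper F2 to nonadeca-10,13-diyn-2-one F3. Semihydrogenation over Pd/CaCO3 poisoned with Pb(OAc)2 should then give (10Z,13Z)-nonadeca-10,13-dien-2-one F4. Its kinetic enolate, lithium (10Z,13Z)-nonadeca-1,10,13-trien-2-olate F5, formed with LiN(SiMe3)2 at −78 °C, is added to 7, and the route is rejoined at 15.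

3. Step 10 (semihydrogenation). With two triple bonds to be stopped at the alkene stage in one flask, over-reduction to monoenes, incomplete conversion and cis-to-trans isomerisation may occur. Fallback, one Z-alkene is brought in ready-made so that only one triple bond has to be reduced: setting out from 11, commercial (Z)-oct-2-en-1-ol is converted with CBr4/PPh3 into (Z)-1-bromooct-2-ene F6, which is coupled with 11 through copper acetylide 13 under CuI/K2CO3 in DMF to give (13Z)-1-[(3S,5S)-3,5-bis[(tert-butyldimethylsilyl)oxy]-1-hydroxycyclohexyl]nonadec-13-en-10-yn-2-one F7; semihydrogenation of its single alkyne should return the route at 15.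

Further compounds
F1 | step 8 | trimethyl(undec-1-en-10-yn-2-yloxy)silane | C=C(O[Si](C)(C)C)CCCCCCCC#C
F2 | step 9 | (10-oxoundec-1-yn-1-yl)copper | [Cu]C#CCCCCCCCC(C)=O
F3 | step 9 | nonadeca-10,13-diyn-2-one | CCCCCC#CCC#CCCCCCCCC(C)=O
F4 | step 9 | (10Z,13Z)-nonadeca-10,13-dien-2-one | CCCCC/C=C\C/C=C\CCCCCCCC(C)=O
F5 | step 9 | lithium (10Z,13Z)-nonadeca-1,10,13-trien-2-olate | [Li]OC(=C)CCCCCCC/C=C\C/C=C\CCCCC
F6 | step 10 | (Z)-1-bromooct-2-ene | CCCCC/C=C\CBr
F7 | step 10 | (13Z)-1-[(3S,5S)-3,5-bis[(tert-butyldimethylsilyl)oxy]-1-hydroxycyclohexyl]nonadec-13-en-10-yn-2-one | CCCCC/C=C\CC#CCCCCCCCC(=O)CC1(O)C[C@@H](O[Si](C)(C)C(C)(C)C)C[C@H](O[Si](C)(C)C(C)(C)C)C1
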